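**Retrosynthetic overview**
1. The strategy rests on C1 of the 1,2-dihydronaphthalene: a methine bonded only to the pendant ring, to C2 and to the ring-fusion carbon C8a of ring A. It therefore maps onto the formyl carbon of an aryl aldehyde placed between a C2 enolate and ring A.
2. The 6-carboxy-2-pyrone is read as the ring-cleavage lactone of a 5-substituted pyrogallol, so the pendant ring is carried as 3,4,5-tris(benzyloxy)phenyl (which also stabilises a C1 cation) and ring A as its dimethyl ether.
3. Key disconnections: C1–C2 (oxazolidinone boron aldol) and C1–C8a (Friedel–Crafts) in one flask; C3=C4 and the C3 carboxyl come from a Stobbe half-ester of veratraldehyde and dimethyl succinate.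
4. Ring order: ring A is bought, ring B closes in the key step, the pyrone ring is made last from the pendant arene by peracid cleavage, then the ring A methyl ethers are removed.

Key step: step 3

Remark (assumptions): the conjugated methyl ester is saponified before the base-sensitive pyrone exists, so that the last step is only an ether cleavage; the 2-pyrone is assumed to tolerate BBr3 at or below 0 °C.

**Step 1**
Reactants: 1 veratraldehyde (3,4-dimethoxybenzaldehyde); 2 dimethyl succinate
Product: 4 (3E)-4-(3,4-dimethoxyphenyl)-3-(methoxycarbonyl)but-3-enoic acid, via paraconate lactone 3 (not isolated)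
Conditions: NaOMe, MeOH, reflux; then aq HCl
Reagents that add atoms: none
Why: Stobbe condensation, in which the succinate enolate adds to the aldehyde, the alkoxide closes onto the distal ester to lactone 3 and E1cB opening of the lactone should give the half-ester with only the saturated carboxyl free and the aryl group trans to the conjugated ester, the (E) geometry that is favoured for aryl aldehydes and that places the arene cis to the CH2 group.

**Step 2**
Reactants: 4 (3E)-4-(3,4-dimethoxyphenyl)-3-(methoxycarbonyl)but-3-enoic acid; 5 (R)-4-benzyloxazolidin-2-one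
Product: 7 (4R)-4-benzyl-3-[(3E)-4-(3,4-dimethoxyphenyl)-3-(methoxycarbonyl)but-3-enoyl]oxazolidin-2-one, via pivalic mixed anhydride 6 (not isolated)
Conditions: t-BuCOCl, Et3N, THF, −20 °C; then 5, LiCl, −20 °C → rt
Reagents that add atoms: none
Why: N-acylation of an oxazolidinone through a mixed pivalic anhydride (LiCl/Et3N variant), in which the lithium-activated oxazolidinone attacks the less hindered carbonyl of 6 and the mild amine base should neither move the (E)-alkene out of conjugation nor touch the stereocentre of 5.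

**Step 3**
Reactants: 7 (4R)-4-benzyl-3-[(3E)-4-(3,4-dimethoxyphenyl)-3-(methoxycarbonyl)but-3-enoyl]oxazolidin-2-one; 8 3,4,5-tris(benzyloxy)benzaldehyde
Product: 11 methyl (1R,2S)-2-{[(4R)-4-benzyl-2-oxooxazolidin-3-yl]carbonyl}-6,7-dimethoxy-1-[3,4,5-tris(benzyloxy)phenyl]-1,2-dihydronaphthalene-3-carboxylate, via boron enolate 9 (not isolated), via boron aldolate 10 (not isolated)
Conditions: Bu2BOTf, iPr2NEt, CH2Cl2, 0 °C; 8, −78 → 0 °C; then BF3·OEt2 (excess), −40 → 0 °C; aq NaHCO3
Reagents that add atoms: none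
Why: Proposed new method: Bu2BOTf/iPr2NEt should convert 7 into the Z boron enolate 9, which adds through its α-carbon to aldehyde 8 in a closed chair (Zimmerman–Traxler) transition state to form C1–C2 as the syn boron aldolate 10, and excess BF3·OEt2 should then ionise the benzylic C–O bond of 10 to a cation stabilised by the para benzyloxy group, which is captured by the 3,4-dimethoxyphenyl ring at the carbon para to its 3-methoxy group to form C1–C8a, with rearomatisation. The closest known reaction type is the same sequence run as two operations, an oxazolidinone boron aldol (Evans syn-aldol) followed by acid-mediated Friedel–Crafts cyclisation of the isolated benzylic carbinol to a 1-aryl-1,2-dihydronaphthalene, so that only the ionisation of the boron aldolate in the same flask is untested. Ring B closes as a six-membered intramolecular Friedel–Crafts alkylation, 6-endo with respect to the arene π bond that attacks. C2 is set in the aldol ((S) in the numbering of 11) by the (R)-4-benzyl group of the auxiliary, which blocks one enolate face in the dipole-opposed transition state, and C1 is set (R) in the cation closure, where the aryl group lies anti to the C2 acyl group (both pseudoaxial in the half-chair, clear of C8–H and of the C3 ester), so that either carbinol epimer should converge on the 1,2-trans product. The step needs α- rather than γ-attack of the dienolate, ring closure faster than retro-aldol or loss of the C2 proton from the cation, closure para rather than ortho to a methoxy group, and intact benzyl ethers; the boron-bound closed transition state, the (E)-alkene that holds the arene cis to C2, the lower hindrance of C6 of the veratryl ring and the low temperature of the Lewis acid stage are relied on for these.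

**Step 4**
Reactants: 11 methyl (1R,2S)-2-{[(4R)-4-benzyl-2-oxooxazolidin-3-yl]carbonyl}-6,7-dimethoxy-1-[3,4,5-tris(benzyloxy)phenyl]-1,2-dihydronaphthalene-3-carboxylate
Product: 13 (1R,2S)-6,7-dimethoxy-3-(methoxycarbonyl)-1-[3,4,5-tris(benzyloxy)phenyl]-1,2-dihydronaphthalene-2-carboxylic acid, via peroxy acid 12 (not isolated)
Conditions: LiOH·H2O, 30% H2O2, THF/H2O (3:1), 0 °C; aq Na2SO3; 1 M HCl
Reagents that add atoms: hydrogen peroxide, OO (one oxygen, the OH oxygen of the new carboxyl group)
Why: Hydroperoxide cleavage of an N-acyloxazolidinone, in which LiOOH attacks the exocyclic imide carbonyl and sulfite reduces peroxy acid 12, while at 0 °C the conjugated methyl ester and the β-aryl acrylate should not react and C2 is secure because, with C1 fixed, the 1,2-trans arrangement is the more stable one.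

**Step 5**
Reactants: 13 (1R,2S)-6,7-dimethoxy-3-(methoxycarbonyl)-1-[3,4,5-tris(benzyloxy)phenyl]-1,2-dihydronaphthalene-2-carboxylic acid
Product: 14 (1R,2S)-6,7-dimethoxy-1-[3,4,5-tris(benzyloxy)phenyl]-1,2-dihydronaphthalene-2,3-dicarboxylic acid
Conditions: LiOH, THF/H2O, 40 °C, argon; 1 M HCl
Reagents that add atoms: lithium hydroxide (LiOH), [Li+].[OH-] (the OH oxygen of the new carboxyl group)
Why: Saponification (acyl–oxygen cleavage by hydroxide) of the conjugated methyl ester at a stage where no pyrone or free catechol is present, with C2 α to a carboxylate and therefore not expected to epimerise, and with the benzyl and methyl ethers inert.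

**Step 6**
Reactants: 14 (1R,2S)-6,7-dimethoxy-1-[3,4,5-tris(benzyloxy)phenyl]-1,2-dihydronaphthalene-2,3-dicarboxylic acid
Product: 15 (1R,2S)-6,7-dimethoxy-1-(3,4,5-trihydroxyphenyl)-1,2-dihydronaphthalene-2,3-dicarboxylic acid
Conditions: BCl3 (1 M in CH2Cl2), pentamethylbenzene, CH2Cl2, −78 °C; then H2O; used at once under argon
Reagents that add atoms: none
Why: Lewis-acid debenzylation with BCl3 and pentamethylbenzene as cation scavenger, which at −78 °C should cleave the three aryl benzyl ethers while the aryl methyl ethers, the acids and the C3=C4 alkene (which hydrogenolysis would reduce) are untouched and the scavenger intercepts benzyl cations before they alkylate the electron-rich rings.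

**Step 7**
Reactants: 15 (1R,2S)-6,7-dimethoxy-1-(3,4,5-trihydroxyphenyl)-1,2-dihydronaphthalene-2,3-dicarboxylic acid
Product: 18 (1R,2S)-1-(6-carboxy-2-oxo-2H-pyran-4-yl)-6,7-dimethoxy-1,2-dihydronaphthalene-2,3-dicarboxylic acid, via hydroxy-ortho-quinone 16 (not isolated), via muconic anhydride 17 (not isolated)
Conditions: CH3CO3H (in AcOH), AcOH, 15–20 °C, dark
Reagents that add atoms: peracetic acid, CC(=O)OO (one oxygen, in the pyrone carboxyl group)
Why: Peracid ring cleavage of a vicinal trihydroxyarene, in which oxidation to quinone 16, Baeyer–Villiger-type oxygen insertion between the two carbonyls to the seven-membered anhydride 17 and attack of the enol hydroxyl on the distal anhydride carbonyl should give the 6-carboxy-2-pyrone, the two insertion sites being equivalent by the local symmetry of the 5-substituted pyrogallol, while ring A as its dimethyl ether and the electron-poor C3=C4 alkene react more slowly.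

**Step 8**
Reactants: 18 (1R,2S)-1-(6-carboxy-2-oxo-2H-pyran-4-yl)-6,7-dimethoxy-1,2-dihydronaphthalene-2,3-dicarboxylic acid
Product: 19 (1R,2S)-1-(6-carboxy-2-oxo-2H-pyran-4-yl)-6,7-dihydroxy-1,2-dihydronaphthalene-2,3-dicarboxylic acid (target, CNP0195322.1)
Conditions: BBr3, CH2Cl2, −78 → 0 °C; then H2O, 0 °C; reverse-phase purification
Reagents that add atoms: none
Why: Aryl methyl ether cleavage with BBr3 (complexation at oxygen, bromide attack on methyl, hydrolysis of the aryl borates), under acidic non-basic conditions that should leave the 2-pyrone, the three acids, the alkene and both stereocentres untouched.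

**Compound list**
1 | veratraldehyde (3,4-dimethoxybenzaldehyde) | COc1ccc(C=O)cc1OC | starting material
2 | dimethyl succinate | COC(=O)CCC(=O)OC | starting material
3 | methyl 2-(3,4-dimethoxyphenyl)-5-oxotetrahydrofuran-3-carboxylate (paraconate lactone, racemic diastereomer mixture) | COC(=O)C1CC(=O)OC1c1ccc(OC)c(OC)c1 | intermediate
4 | (3E)-4-(3,4-dimethoxyphenyl)-3-(methoxycarbonyl)but-3-enoic acid | COC(=O)/C(CC(=O)O)=C/c1ccc(OC)c(OC)c1 | intermediate
5 | (R)-4-benzyloxazolidin-2-one | O=C1N[C@H](Cc2ccccc2)CO1 | starting material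
6 | (3E)-4-(3,4-dimethoxyphenyl)-3-(methoxycarbonyl)but-3-enoic pivalic anhydride | COC(=O)/C(CC(=O)OC(=O)C(C)(C)C)=C/c1ccc(OC)c(OC)c1 | intermediate
7 | (4R)-4-benzyl-3-[(3E)-4-(3,4-dimethoxyphenyl)-3-(methoxycarbonyl)but-3-enoyl]oxazolidin-2-one | COC(=O)/C(CC(=O)N1[C@H](Cc2ccccc2)COC1=O)=C/c1ccc(OC)c(OC)c1 | intermediate
8 | 3,4,5-tris(benzyloxy)benzaldehyde | O=Cc1cc(OCc2ccccc2)c(OCc2ccccc2)c(OCc2ccccc2)c1 | starting material
9 | dibutylboron Z-enolate of 7: (4R)-4-benzyl-3-[(1Z,3E)-1-(dibutylboryloxy)-4-(3,4-dimethoxyphenyl)-3-(methoxycarbonyl)buta-1,3-dien-1-yl]oxazolidin-2-one | CCCCB(CCCC)O/C(=C\C(C(=O)OC)=C/c1ccc(OC)c(OC)c1)N1[C@H](Cc2ccccc2)COC1=O | intermediate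
10 | dibutylboron syn-aldolate: (4R)-4-benzyl-3-{(2R,3E)-2-[(R)-(dibutylboryloxy)[3,4,5-tris(benzyloxy)phenyl]methyl]-4-(3,4-dimethoxyphenyl)-3-(methoxycarbonyl)but-3-enoyl}oxazolidin-2-one | O=C(N1[C@H](Cc2ccccc2)COC1=O)[C@H](/C(C(=O)OC)=C\c1ccc(OC)c(OC)c1)[C@@H](OB(CCCC)CCCC)c1cc(OCc2ccccc2)c(OCc2ccccc2)c(OCc2ccccc2)c1 | intermediate
11 | methyl (1R,2S)-2-{[(4R)-4-benzyl-2-oxooxazolidin-3-yl]carbonyl}-6,7-dimethoxy-1-[3,4,5-tris(benzyloxy)phenyl]-1,2-dihydronaphthalene-3-carboxylate (1,2-trans) | COC(=O)C1=Cc2cc(OC)c(OC)cc2[C@@H](c2cc(OCc3ccccc3)c(OCc3ccccc3)c(OCc3ccccc3)c2)[C@@H]1C(=O)N1[C@H](Cc2ccccc2)COC1=O | intermediate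
12 | (1R,2S)-6,7-dimethoxy-3-(methoxycarbonyl)-1-[3,4,5-tris(benzyloxy)phenyl]-1,2-dihydronaphthalene-2-carboperoxoic acid | COC(=O)C1=Cc2cc(OC)c(OC)cc2[C@@H](c2cc(OCc3ccccc3)c(OCc3ccccc3)c(OCc3ccccc3)c2)[C@@H]1C(=O)OO | intermediate
13 | (1R,2S)-6,7-dimethoxy-3-(methoxycarbonyl)-1-[3,4,5-tris(benzyloxy)phenyl]-1,2-dihydronaphthalene-2-carboxylic acid | COC(=O)C1=Cc2cc(OC)c(OC)cc2[C@@H](c2cc(OCc3ccccc3)c(OCc3ccccc3)c(OCc3ccccc3)c2)[C@@H]1C(=O)O | intermediate
14 | (1R,2S)-6,7-dimethoxy-1-[3,4,5-tris(benzyloxy)phenyl]-1,2-dihydronaphthalene-2,3-dicarboxylic acid | OC(=O)C1=Cc2cc(OC)c(OC)cc2[C@@H](c2cc(OCc3ccccc3)c(OCc3ccccc3)c(OCc3ccccc3)c2)[C@@H]1C(=O)O | intermediate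
15 | (1R,2S)-6,7-dimethoxy-1-(3,4,5-trihydroxyphenyl)-1,2-dihydronaphthalene-2,3-dicarboxylic acid | OC(=O)C1=Cc2cc(OC)c(OC)cc2[C@@H](c2cc(O)c(O)c(O)c2)[C@@H]1C(=O)O | intermediate
16 | (1R,2S)-1-(5-hydroxy-3,4-dioxocyclohexa-1,5-dien-1-yl)-6,7-dimethoxy-1,2-dihydronaphthalene-2,3-dicarboxylic acid | OC(=O)C1=Cc2cc(OC)c(OC)cc2[C@@H](C2=CC(=O)C(=O)C(O)=C2)[C@@H]1C(=O)O | intermediate
17 | (1R,2S)-1-(6-hydroxy-2,7-dioxo-2,7-dihydrooxepin-4-yl)-6,7-dimethoxy-1,2-dihydronaphthalene-2,3-dicarboxylic acid | OC(=O)C1=Cc2cc(OC)c(OC)cc2[C@@H](C2=CC(=O)OC(=O)C(O)=C2)[C@@H]1C(=O)O | intermediate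
18 | (1R,2S)-1-(6-carboxy-2-oxo-2H-pyran-4-yl)-6,7-dimethoxy-1,2-dihydronaphthalene-2,3-dicarboxylic acid | OC(=O)C1=Cc2cc(OC)c(OC)cc2[C@@H](c2cc(C(=O)O)oc(=O)c2)[C@@H]1C(=O)O | intermediate
19 | (1R,2S)-1-(6-carboxy-2-oxo-2H-pyran-4-yl)-6,7-dihydroxy-1,2-dihydronaphthalene-2,3-dicarboxylic acid | O=C(O)C1=Cc2cc(O)c(O)cc2[C@@H](c2cc(C(=O)O)oc(=O)c2)[C@@H]1C(=O)O | target

**Step count**
Total: 8 steps. Longest linear sequence: 8 steps (1 and 2 to 19); 5 and 8 enter as purchased materials.

**Steps most likely to fail**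

First, step 3 (the proposed new method). The chelated boron aldolate may ionise slowly, so that retro-aldol, loss of the C2 proton from the cation (which would erase C2) or Lewis-acid cleavage of benzyl ethers outruns ring closure. The fallback is the known two-operation sequence. It sets out from 7 and 8: the aldol is run alone (Bu2BOTf, iPr2NEt, CH2Cl2, −78 → 0 °C; pH 7 buffer, MeOH, H2O2) and the free syn-aldol carbinol F1 is isolated. F1 is then cyclised in a second flask with CF3CO2H in CH2Cl2 at 0 °C, the established protic-acid Friedel–Crafts closure of such benzylic carbinols. This comes back to the route at 11.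

Second, step 7. The hydroxyquinone may couple with unreacted pyrogallol (benzotropolone-type condensation), or the peracid may oxidise ring A or epoxidise the C3=C4 alkene. The fallback sets out from 15 and uses Pb(OAc)4 in MeOH/toluene at 0 °C, the known cleavage of ortho-dihydroxyarenes to cis,cis-muconate methyl esters, which proceeds by fragmentation of the quinone hemiketal and uses no oxygen-transfer reagent. It should give the dimethyl 2-hydroxymuconate F2. Warming F2 in aqueous HCl/AcOH should hydrolyse both esters and close the enol lactone, coming back to the route at 18.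

Third, step 8. The triacid may dissolve poorly in CH2Cl2 so that ether cleavage stalls, and long exposure to BBr3 and HBr may degrade the pyrone. The fallback sets out from 18: Fischer esterification (HCl in MeOH, 50 °C) should give the trimethyl ester F3, which is demethylated in homogeneous solution (BBr3, CH2Cl2, −78 → 0 °C) to the catechol trimethyl ester F4. Acid hydrolysis of the three esters (3 M HCl, 1,4-dioxane, 80 °C, argon; no base, so the pyrone is not opened) then arrives at 19.

**Further compounds**
F1 | step 3 | (4R)-4-benzyl-3-{(2R,3E)-4-(3,4-dimethoxyphenyl)-2-[(R)-hydroxy[3,4,5-tris(benzyloxy)phenyl]methyl]-3-(methoxycarbonyl)but-3-enoyl}oxazolidin-2-one | O=C(N1[C@H](Cc2ccccc2)COC1=O)[C@H](/C(C(=O)OC)=C\c1ccc(OC)c(OC)c1)[C@@H](O)c1cc(OCc2ccccc2)c(OCc2ccccc2)c(OCc2ccccc2)c1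
F2 | step 7 | dimethyl (2E,4Z)-4-[(1R,2S)-2,3-dicarboxy-6,7-dimethoxy-1,2-dihydronaphthalen-1-yl]-2-hydroxyhexa-2,4-dienedioate | OC(=O)C1=Cc2cc(OC)c(OC)cc2[C@@H](C(=C/C(=O)OC)/C=C(O)\C(=O)OC)[C@@H]1C(=O)O
F3 | step 8 | dimethyl (1R,2S)-6,7-dimethoxy-1-[6-(methoxycarbonyl)-2-oxo-2H-pyran-4-yl]-1,2-dihydronaphthalene-2,3-dicarboxylate | COC(=O)C1=Cc2cc(OC)c(OC)cc2[C@@H](c2cc(C(=O)OC)oc(=O)c2)[C@@H]1C(=O)OC
F4 | step 8 | dimethyl (1R,2S)-6,7-dihydroxy-1-[6-(methoxycarbonyl)-2-oxo-2H-pyran-4-yl]-1,2-dihydronaphthalene-2,3-dicarboxylate | COC(=O)C1=Cc2cc(O)c(O)cc2[C@@H](c2cc(C(=O)OC)oc(=O)c2)[C@@H]1C(=O)OC
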